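All runs stem from a simulated flask with constants of no real substance, and the scatter is random.

A constant read off the runs, 1.32 mM, is the balance level of L: the amount of L at which, with G and Z charged as in those batch runs, the fraction of G ending as Q is reckoned to equal the fraction lost.

| setting | Saturday's | Tuesday's | Friday's | south | south-west | west | north-east |
|---|---|---|---|---|---|---|---|
| G | 20 mM | 20 mM | 20 mM | 20 mM | 20 mM (fed, over 25 h) | 20 mM | 20 mM |
| Z | 80 mM | 80 mM | 80 mM | 80.0 mM (in portions, 3, over 25 h) | 80.0 mM | 80.0 mM (fed, over 25 h) | 80.0 mM |
| L | 2.8 mM | 3.9 mM | 6.2 mM | 2.8 mM | 2.8 mM | 2.8 mM | 2.8 mM |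
| remark | run made earlier | run made earlier | run made earlier | first portion at the start, last at 25 h | all else is in the flask from the start; the feed brings no volume worth counting | all else is in the flask from the start; the feed brings no volume worth counting | everything together at the start |
| time |  |  |  | 40 h | 40 h | 40 h | 40 h |

| run | time / h | Q / % | G / % |
|---|---|---|---|
| Saturday's | 2.00 | 30.9 | 62.2 |
| Saturday's | 3.00 | 42.2 | 45.1 |
| Saturday's | 5.00 | 56.7 | 21.4 |
| Saturday's | 8.00 | 65.2 | 5.1 |
| Saturday's | 15.0 | 68.4 | 0 |
| Saturday's | 25.0 | 68.8 | 0.2 |
| Tuesday's | 2.00 | 40.8 | 50.7 |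
| Tuesday's | 6.00 | 71.0 | 6.0 |
| Tuesday's | 12.0 | 74.7 | 0.1 |
| Tuesday's | 20.0 | 74.5 | 0 |
| Tuesday's | 25.0 | 74.8 | 0 |
| Tuesday's | 30.0 | 74.3 | 0.1 |
| Friday's | 5.00 | 80.4 | 2.2 |
| Friday's | 10.0 | 82.6 | 0.4 |
| Friday's | 15.0 | 82.3 | 0.1 |
| Friday's | 20.0 | 82.8 | 0 |
| Friday's | 25.0 | 82.6 | 0.2 |
| Friday's | 30.0 | 82.0 | 0.3 |

(each reading ± 0.3 percentage points)

1. the best flask by amount of Q, in percent of the G charged; "all alike" if 1.5 percentage points covers them all (south / south-west / west / north-east / all alike)
2. amount of Q at the end, in percent of the G charged, south
3. amount of Q at the end, in percent of the G charged, south-west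
4. amount of Q at the end, in percent of the G charged, west
5. amount of Q at the end, in percent of the G charged, north-east

- the numbers in the tables scatter with a standard deviation of 0.3 percentage points

I reason from both ends. Suppose G goes to Q at a pace in proportion to L and is lost at a pace that does not depend on L. With much L, the lost fraction is about the balance level over L; with little L, the kept fraction is about L over the balance level. Joining the ends, the kept fraction is L/(L + level), so kept over lost, a selectivity factor, is L over the level. Lost over kept, times L, gives 1.33 mM on Tuesday's run and 1.31 mM on Friday's, and I take their mean. For Saturday's charge that gives 68.0%, and Saturday's run reads 68.8%; north-east has that charge, so I commit to this figure for north-east. For the dosed flasks, which no run shows, the rule says only that a different end means a different level.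

The forecast names south-west as best, with 68.9%, 70.5%, 68.5% and 68.7% for south, south-west, west and north-east, holding that “Selectivity therefore depends on Q, not on how G is delivered”. The flasks end at 56.2%, 72.7%, 57.0% and 68.9% in that order, so south-west is best.

    Z + L ⇌ X (K = 228 /M, k = 49.5 /M/h)
    G + X → D (k = 152 /M/h)
    D ⇌ L + Q (K = 1.10 M, k = 28.2 /h)
    G + Q → E (k = 7.56 /M/h)

Turned round, the rule gives south-west a level of 1.05 mM, lower than the batch level 1.32 mM, and west 2.11 mM, higher. In west, G + Q went on to E while Z averaged 28.3 mM over the first 25 h, less than the 62.8 mM in north-east. In south-west, G averaged 8.63% of its charge over the first 25 h, and the step from D to L + Q had done the first half of its turnover up to 40 h by 14.1 h.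

For the south-west neighbour with 1.1 mM of L, south-west's level gives 51.2%. The computed flask ends at 50.7%.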